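The easy step came first: the D column already counted Q, so each run gave me one number, the fraction f of the charge in D at the last reading, 22.9 % on Thursday and 17.1 % on Monday, both at 120 min.

| flask | L | Z | remark | time |
|---|---|---|---|---|
| Thursday's | 0.24 M | 180 mM (held) | run made earlier |  |
| Monday's | 0.98 M | 180 mM (held) | run made earlier |  |
| flask | 0.49 M | 180 mM (held) |  | 2.5 h |

- Thursday's (time / min: D / %, Q / %): 30.0: 4.7, 0.8; 60.0: 12.1, 3.0; 90.0: 18.9, 6.9; 120: 22.9, 6.5
- Monday's (time / min: D / %, Q / %): 15.0: 2.5, 0; 40.0: 5.1, 2.2; 80.0: 12.9, 2.1; 120: 17.1, 3.7

(scatter of a reading: 1 percentage point)

* D and Q together at 2.5 h, in percent of the L charged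
* the change that raises the amount of D and Q together at 2.5 h, in percent of the L charged most ("none" if none brings more than 2 percentage points) (winter / midnight / none)
* amount of D and Q together at 2.5 h, in percent of the L charged, after winter

- winter: doubling the transfer coefficient of Z, all else as stated
- midnight: doubling the saturation concentration of Z, all else as stated

- amounts and yields of D count Q too
- at the start none of Z is in solution

In powers of ten, log f for the flask was Thursday's log f plus a time term plus a charge term, so I asked first which input needed care. Time entered with a power of 0.920 on Thursday and 1.10 on Monday, mean 1.01, and added 0.0980. The charge entered through the charge slope, the power of the L charge by which f moves at fixed time, n = −0.208, and added −0.0643. The scatter of one reading was worth 0.0186, so time mattered most and the scatter least. That gave me f = 0.247.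

With Z held, I counted a slope near minus one as Z transfer being the rate-limiting step, and one near zero as not. I took 0.208 as transfer's share of the resistance. On that reading winter halved that share, giving 0.276, and I took midnight to double f, giving 0.494. So I chose midnight.

The forecast said 32 %, above mine, with 43 % after winter and midnight best, holding that “Z supply partly limits the rate”.

The flask gave 25.9 %, and 30.5 % after winter; midnight won, gaining 15 percentage points against 4.6 points. Z dissolves as G, which stood at 64.7 % of saturation at 1.25 h.

    Z ⇌ G, rate k1*(csat - [G]) (kL = 0.0643 min⁻¹)
    L + G → D (k = 0.0214 M⁻¹ min⁻¹)
    2 G → J (k = 0.103 M⁻¹ min⁻¹)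
    G + D ⇌ Q, settled at all times (K = 3.00 M⁻¹)
    L + D → X (k = 0.00581 M⁻¹ min⁻¹)

Carried back to Thursday's charge at the flask's time, the slope turns that result into 0.301; the computed value there is 28.8 %. On a neighbour flask with 1.2 M of L, same time, the slope gives 0.215. The computed result is 19.6 %.

The earlier runs and the new flask are calculated on assumed constants; noise was put on by code.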